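The cyclooctane ring is numbered C1 (lactone α-carbon), C2 (CH with the side chain), C3 (CHOAc), C4, C5 (CHMe), C6 and C7 (cyclopropane CH groups), C8 (lactone β-carbon). Everything rests on cutting C2–C3 and C7–C8: C3 carries oxygen and stands 1,5 to C7, so C3–C7 is a latent 1,5-dialdehyde and C8–C1–C2 a β-keto ester dianion (C1 as ketone). One Lewis-acid [3+5] annulation of an open-chain aldehyde acetal with an open-chain 1,3-bis(silyloxy)diene forms both bonds and a temporary C3–O–C7 bridge (9-oxabicyclo[3.3.1]nonane). Bridge opening, cyclopropanation of C6=C7 and carbonylation at C1 complete the target.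

Key step: step 8

Assumption: commercial (R)-citronellal and (R)-citronellic acid are taken as highly enantioenriched; the ring locants C1–C8 defined above are used in the Why lines.

Step 1
Reactants: 1 (R)-citronellal
Product: 2 (6R)-8,8-dimethoxy-2,6-dimethyloct-2-ene
Conditions: HC(OMe)3, MeOH, PPTS (cat.), 0 to 23 °C
Reagents that add atoms: trimethyl orthoformate, COC(OC)OC
Why: Acid-catalysed acetalisation with the orthoformate as water scavenger masks the aldehyde as the acetal that later becomes C7, under conditions mild enough to avoid the carbonyl-ene cyclisation of citronellal, and leaves the stereocentre untouched.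

Step 2
Reactants: 2 (6R)-8,8-dimethoxy-2,6-dimethyloct-2-ene
Product: 3 (4R)-6,6-dimethoxy-4-methylhexanal
Conditions: O3, CH2Cl2, −78 °C; then Me2S, −78 to 23 °C
Reagents that add atoms: ozone, [O-][O+]=O
Why: Ozonolysis with reductive work-up should cleave the trisubstituted alkene to the aldehyde while the acetal is inert.

Step 3
Reactants: 3 (4R)-6,6-dimethoxy-4-methylhexanal
Product: 4 (4R)-6,6-dimethoxy-4-methylhex-1-en-1-yl acetate (E/Z mixture)
Conditions: Ac2O, KOAc, Et3N, 120 °C
Reagents that add atoms: acetic anhydride, CC(=O)OC(C)=O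
Why: Enol acetate formation (O-acetylation of the aldehyde enolate) installs the C=C bond needed to excise one carbon, under basic conditions that keep the acetal intact.

Step 4
Reactants: 4 (4R)-6,6-dimethoxy-4-methylhex-1-en-1-yl acetate
Product: 5 (3R)-5,5-dimethoxy-3-methylpentanal
Conditions: O3, CH2Cl2, −78 °C; then Me2S
Reagents that add atoms: ozone, [O-][O+]=O
Why: Ozonolysis of the enol acetate removes the terminal carbon as a formyl derivative (dehomologation), so that the aldehyde carbon (future C3) and the acetal carbon (future C7) flank the methyl-bearing stereocentre (future C5, R).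

Step 5
Reactants: 6 (R)-citronellic acid
Product: 8 methyl (5R)-5,9-dimethyl-3-oxodec-8-enoate, via acyl imidazole 7 (not isolated)
Conditions: CDI, THF, 23 °C; then MeO2CCH2CO2K, MgCl2, Et3N, THF, 23 to 50 °C; 1 M HCl
Reagents that add atoms: potassium methyl malonate, COC(=O)CC(=O)[O-].[K+]; 1,1'-carbonyldiimidazole, O=C(n1ccnc1)n1ccnc1 (imidazolyl group of 7 only)
Why: C-Acylation of the magnesium malonate half-ester enolate by the acyl imidazole followed by decarboxylation (Claisen-type condensation) should give the β-keto ester without touching the stereocentre that becomes the side-chain centre.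

Step 6
Reactants: 8 methyl (5R)-5,9-dimethyl-3-oxodec-8-enoate
Product: 9 methyl (5R)-5,9-dimethyl-3-(trimethylsilyloxy)deca-2,8-dienoate
Conditions: Me3SiCl, Et3N, hexane, 23 °C
Reagents that add atoms: chlorotrimethylsilane, C[Si](C)(C)Cl
Why: Silyl enol ether formation from the enolised β-keto ester gives the vinylogous ester needed for γ-deprotonation.

Step 7
Reactants: 9 methyl (5R)-5,9-dimethyl-3-(trimethylsilyloxy)deca-2,8-dienoate
Product: 10 (5R)-1-methoxy-5,9-dimethyl-1,3-bis(trimethylsilyloxy)deca-1,3,8-triene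
Conditions: LiN(iPr)2, THF, −78 °C; Me3SiCl, −78 to 0 °C
Reagents that add atoms: chlorotrimethylsilane, C[Si](C)(C)Cl
Why: Kinetic γ-deprotonation of the vinylogous ester and O-silylation of the dienolate (second silyl enol ether formation) should give the 1,3-bis(silyloxy)diene, a β-keto ester dianion equivalent, mainly as the 3Z isomer.

Step 8
Reactants: 5 (3R)-5,5-dimethoxy-3-methylpentanal; 10 (5R)-1-methoxy-5,9-dimethyl-1,3-bis(trimethylsilyloxy)deca-1,3,8-triene
Product: 12 methyl (1R,4R,5S,7R)-7-methyl-4-[(2R)-6-methylhept-5-en-2-yl]-3-oxo-9-oxabicyclo[3.3.1]nonane-2-carboxylate, via oxanyl silyl ketene acetal 11 (not isolated)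
Conditions: TMSOTf (0.2 equiv), 2,6-di-tert-butyl-4-methylpyridine (0.05 equiv), CH2Cl2, −78 to −40 °C; aq. NaHCO3
Reagents that add atoms: none
Why: TMSOTf ionises the dimethyl acetal of 5 and the aldehyde oxygen traps the methoxycarbenium ion (6-exo-trig, neighbouring-group participation), which gives an oxanyl oxocarbenium ion at the former aldehyde carbon; the γ-terminus of diene 10 adds to it (vinylogous Mukaiyama aldol, C2–C3) to give 11. Ionisation of the remaining ring acetal and attack of the silyl ketene acetal carbon on the second oxocarbenium ion (6-endo-trig with respect to the new oxanone ring, chair transition state) forms C7–C8 and so closes the eight-membered carbocycle as a 9-oxabicyclo[3.3.1]nonane. The closest known reaction type is the Lewis-acid-promoted [3+5] annulation of 1,3-bis(silyloxy)dienes with 1,5-dicarbonyl compounds and their acetals. C3 and C7 should be set by axial attack on the half-chair oxocarbenium ions with the C5 methyl group equatorial, the bridge demanding the cis-2,6-diaxial arrangement, so both follow from C5; C2 should be set in the first addition by an antiperiplanar open transition state that keeps its hydrogen over the ring and the branched chain away from ring C4; C8 is a labile β-keto ester centre. The step needs site selectivity (diene terminus to the former aldehyde carbon, internal α-carbon to the former acetal carbon), secured by the oxygen participation and the higher nucleophilicity of the diene terminus, and chemoselectivity over the trisubstituted alkene, secured by the far higher nucleophilicity of the silyl enol ethers at −78 °C.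

Step 9
Reactants: 12 methyl (1R,4R,5S,7R)-7-methyl-4-[(2R)-6-methylhept-5-en-2-yl]-3-oxo-9-oxabicyclo[3.3.1]nonane-2-carboxylate
Product: 15 methyl (3R,4S,6R)-4-hydroxy-6-methyl-3-[(2R)-6-methylhept-5-en-2-yl]-2-(trifluoromethanesulfonyloxy)cycloocta-1,7-diene-1-carboxylate, via disodium alkoxide dienolate 13 (not isolated), via trimethylsilyl ether 14 (not isolated)
Conditions: NaH (2.5 equiv), THF, 0 to 23 °C; Me3SiCl (1.1 equiv), −78 °C; PhNTf2 (1.2 equiv), −78 to 0 °C; then 1 M aq. HCl, THF, 0 °C
Reagents that add atoms: N-phenylbis(trifluoromethanesulfonimide), O=S(=O)(N(c1ccccc1)S(=O)(=O)C(F)(F)F)C(F)(F)F; chlorotrimethylsilane, C[Si](C)(C)Cl (silyl group of 14 only); sodium hydride, [Na+].[H-] (sodium of 13 only)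
Why: Retro-oxa-Michael (E1cB) opening from the β-keto ester enolate should cleave only the C7–O bond, excess NaH then turns the alkylidene β-keto ester into the extended dienolate by deprotonation at C6 (it cannot re-close and C2 is never enolised), the alkoxide is capped as its silyl ether, O-sulfonylation of the dienolate gives the dienyl triflate (enol triflate formation) and the acid work-up frees the C3 alcohol.

Step 10
Reactants: 15 methyl (3R,4S,6R)-4-hydroxy-6-methyl-3-[(2R)-6-methylhept-5-en-2-yl]-2-(trifluoromethanesulfonyloxy)cycloocta-1,7-diene-1-carboxylate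
Product: 16 methyl (3R,4R,6R)-6-methyl-3-[(2R)-6-methylhept-5-en-2-yl]-4-(4-nitrobenzoyloxy)-2-(trifluoromethanesulfonyloxy)cycloocta-1,7-diene-1-carboxylate
Conditions: 4-O2NC6H4CO2H, PPh3, DIAD, toluene, 0 to 23 °C
Reagents that add atoms: 4-nitrobenzoic acid, OC(=O)c1ccc(cc1)[N+](=O)[O-]
Why: Mitsunobu esterification proceeds by SN2 displacement of the oxyphosphonium ion and should invert C3 to the configuration of the target, 4-nitrobenzoic acid being the acid of choice for a hindered secondary alcohol.

Step 11
Reactants: 16 methyl (3R,4R,6R)-6-methyl-3-[(2R)-6-methylhept-5-en-2-yl]-4-(4-nitrobenzoyloxy)-2-(trifluoromethanesulfonyloxy)cycloocta-1,7-diene-1-carboxylate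
Product: 17 (5R,7R,8R)-7-hydroxy-2-(hydroxymethyl)-5-methyl-8-[(2R)-6-methylhept-5-en-2-yl]cycloocta-1,3-dien-1-yl trifluoromethanesulfonate
Conditions: iBu2AlH (6 equiv), CH2Cl2, −78 to −40 °C; aq. KNaC4H4O6
Reagents that add atoms: none
Why: Hydride reduction with iBu2AlH should convert the conjugated methyl ester into the allylic alcohol (the future lactone CH2) and cleave the 4-nitrobenzoate in the same operation, vinyl triflates being inert to it at low temperature.

Step 12
Reactants: 17 (5R,7R,8R)-7-hydroxy-2-(hydroxymethyl)-5-methyl-8-[(2R)-6-methylhept-5-en-2-yl]cycloocta-1,3-dien-1-yl trifluoromethanesulfonate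
Product: 18 (1S,4R,5R,7R,8S)-5-hydroxy-2-(hydroxymethyl)-7-methyl-4-[(2R)-6-methylhept-5-en-2-yl]bicyclo[6.1.0]non-2-en-3-yl trifluoromethanesulfonate
Conditions: Et2Zn, CH2I2, CH2Cl2, −10 to 0 °C; aq. NH4Cl
Reagents that add atoms: diiodomethane, ICI
Why: Simmons–Smith cyclopropanation is stereospecific for the cis C6=C7 bond (cis ring fusion) and is delivered by the zinc alkoxides, that of the C3 hydroxyl directing the methylene to its own face, which is also the face opposite the allylic C5 methyl group, while the tetrasubstituted triflate alkene and the undirected side-chain alkene should react more slowly.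

Step 13
Reactants: 18 (1S,4R,5R,7R,8S)-5-hydroxy-2-(hydroxymethyl)-7-methyl-4-[(2R)-6-methylhept-5-en-2-yl]bicyclo[6.1.0]non-2-en-3-yl trifluoromethanesulfonate
Product: 19 deacetyl target (C3 alcohol; 2S,3R,5R,6S,7S in the overview locants)
Conditions: Pd(PPh3)4 (10 mol %), CO (1 atm), n-Bu3N, LiCl, MeCN, 60 °C
Reagents that add atoms: carbon monoxide, [C-]#[O+]
Why: Oxidative addition of the vinyl triflate to zerovalent palladium, CO insertion and trapping of the acylpalladium by the cis allylic alcohol (carbonylative lactonisation) should form the butenolide with its carbonyl on C1, the C3 hydroxyl staying free because it could only give a strained bridged lactone.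

Step 14
Reactants: 19 deacetyl target (C3 alcohol)
Product: 20 target CNP0018922.1
Conditions: Ac2O, DMAP (cat.), pyridine, CH2Cl2, 23 °C
Reagents that add atoms: acetic anhydride, CC(=O)OC(C)=O
Why: DMAP-catalysed O-acylation of the secondary alcohol should give the acetate without touching any stereocentre.

Compound list
1 | (R)-citronellal, (3R)-3,7-dimethyloct-6-enal | O=CC[C@H](C)CCC=C(C)C | starting material
2 | (6R)-8,8-dimethoxy-2,6-dimethyloct-2-ene | COC(OC)C[C@H](C)CCC=C(C)C | intermediate
3 | (4R)-6,6-dimethoxy-4-methylhexanal | COC(OC)C[C@H](C)CCC=O | intermediate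
4 | (4R)-6,6-dimethoxy-4-methylhex-1-en-1-yl acetate, E/Z mixture | COC(OC)C[C@H](C)CC=COC(C)=O | intermediate
5 | (3R)-5,5-dimethoxy-3-methylpentanal | COC(OC)C[C@H](C)CC=O | intermediate
6 | (R)-citronellic acid, (3R)-3,7-dimethyloct-6-enoic acid | OC(=O)C[C@H](C)CCC=C(C)C | starting material
7 | 1-[(3R)-3,7-dimethyloct-6-enoyl]imidazole | O=C(C[C@H](C)CCC=C(C)C)n1ccnc1 | intermediate (not isolated)
8 | methyl (5R)-5,9-dimethyl-3-oxodec-8-enoate | COC(=O)CC(=O)C[C@H](C)CCC=C(C)C | intermediate
9 | methyl (5R)-5,9-dimethyl-3-(trimethylsilyloxy)deca-2,8-dienoate | COC(=O)C=C(O[Si](C)(C)C)C[C@H](C)CCC=C(C)C | intermediate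
10 | (5R)-1-methoxy-5,9-dimethyl-1,3-bis(trimethylsilyloxy)deca-1,3,8-triene, mainly 3Z | COC(O[Si](C)(C)C)=CC(O[Si](C)(C)C)=C[C@H](C)CCC=C(C)C | intermediate
11 | (4R,5R)-1-methoxy-4-[(2S,4R)-6-methoxy-4-methyloxan-2-yl]-5,9-dimethyl-1-(trimethylsilyloxy)deca-1,8-dien-3-one | COC1C[C@H](C)C[C@H](O1)[C@@H]([C@H](C)CCC=C(C)C)C(=O)C=C(OC)O[Si](C)(C)C | intermediate (not isolated)
12 | methyl (1R,4R,5S,7R)-7-methyl-4-[(2R)-6-methylhept-5-en-2-yl]-3-oxo-9-oxabicyclo[3.3.1]nonane-2-carboxylate (C2 epimers and enol form) | O1[C@H]2C[C@@H](C)C[C@@H]1C(C(=O)OC)C(=O)[C@@H]2[C@H](C)CCC=C(C)C | intermediate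
13 | disodium salt of the ring-opened 4-alkoxide 2-dienolate of methyl (3R,4S,6R)-6-methyl-3-[(2R)-6-methylhept-5-en-2-yl]cycloocta-1,7-diene-1-carboxylate | [Na+].[Na+].[O-][C@H]1C[C@@H](C)/C=C\C(C(=O)OC)=C([O-])/[C@@H]1[C@H](C)CCC=C(C)C | intermediate (not isolated)
14 | 4-O-trimethylsilyl ether of 15 | C[Si](C)(C)O[C@H]1C[C@@H](C)/C=C\C(C(=O)OC)=C(OS(=O)(=O)C(F)(F)F)/[C@@H]1[C@H](C)CCC=C(C)C | intermediate (not isolated)
15 | methyl (3R,4S,6R)-4-hydroxy-6-methyl-3-[(2R)-6-methylhept-5-en-2-yl]-2-(trifluoromethanesulfonyloxy)cycloocta-1,7-diene-1-carboxylate | O[C@H]1C[C@@H](C)/C=C\C(C(=O)OC)=C(OS(=O)(=O)C(F)(F)F)/[C@@H]1[C@H](C)CCC=C(C)C | intermediate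
16 | methyl (3R,4R,6R)-6-methyl-3-[(2R)-6-methylhept-5-en-2-yl]-4-(4-nitrobenzoyloxy)-2-(trifluoromethanesulfonyloxy)cycloocta-1,7-diene-1-carboxylate | O=C(O[C@@H]1C[C@@H](C)/C=C\C(C(=O)OC)=C(OS(=O)(=O)C(F)(F)F)/[C@@H]1[C@H](C)CCC=C(C)C)c1ccc(cc1)[N+](=O)[O-] | intermediate
17 | (5R,7R,8R)-7-hydroxy-2-(hydroxymethyl)-5-methyl-8-[(2R)-6-methylhept-5-en-2-yl]cycloocta-1,3-dien-1-yl trifluoromethanesulfonate | O[C@@H]1C[C@@H](C)/C=C\C(CO)=C(OS(=O)(=O)C(F)(F)F)/[C@@H]1[C@H](C)CCC=C(C)C | intermediate
18 | (1S,4R,5R,7R,8S)-5-hydroxy-2-(hydroxymethyl)-7-methyl-4-[(2R)-6-methylhept-5-en-2-yl]bicyclo[6.1.0]non-2-en-3-yl trifluoromethanesulfonate | O[C@@H]1C[C@@H](C)[C@@H]2C[C@@H]2\C(CO)=C(OS(=O)(=O)C(F)(F)F)/[C@@H]1[C@H](C)CCC=C(C)C | intermediate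
19 | deacetyl target: butenolide-fused cis-bicyclo[6.1.0]nonene with free C3 hydroxyl (2S,3R,5R,6S,7S; side chain 2R) | O[C@@H]1C[C@@H](C)[C@@H]2C[C@@H]2C2=C(C(=O)OC2)[C@@H]1[C@H](C)CCC=C(C)C | intermediate
20 | target CNP0018922.1, the C3 acetate of 19 | CC(=O)O[C@@H]1C[C@@H](C)[C@@H]2C[C@@H]2C2=C(C(=O)OC2)[C@@H]1[C@H](C)CCC=C(C)C | target

Total step count: 14. Longest linear sequence: 11 steps (steps 1–4 and 8–14); steps 5–7 make the second fragment.

Steps most likely to fail

Step 8. The first carbon–carbon bond may form at the acetal-derived carbon instead of the aldehyde-derived one, facial selectivity at C2 may be poor, or the cascade may stall after the first bond. The fallback separates the two bond formations and sets out from 5 and 8. The β-keto ester dianion of 8 (NaH, then n-BuLi, THF, 0 °C) is added through its γ-carbon to aldehyde 5 at −78 °C. This gives methyl (5R)-4-[(3R)-1-hydroxy-5,5-dimethoxy-3-methylpentyl]-5,9-dimethyl-3-oxodec-8-enoate F1 as a mixture at the two new centres. Catalytic TMSOTf or BF3·OEt2 in CH2Cl2 then closes the 2-methoxyoxane by transacetalisation and, after ionisation, the second ring by attack of the β-keto ester enol on the oxocarbenium ion. Only the diastereomers able to reach the chair–chair bicycle cyclise, and the route is rejoined at 12.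

Step 9. The oxygen bridge may re-close before the dienolate forms, sulfonylation may occur at the alkoxide oxygen, or enolisation towards C2 may erode its configuration. The fallback replaces the strong base by a silyl triflate and sets out from 12. TBSOTf and Et3N (CH2Cl2, 0 °C) open the bridge by β-elimination from the silyl enol ether and silylate both oxygens, giving methyl (3R,4S,6R)-2,4-bis(tert-butyldimethylsilyloxy)-6-methyl-3-[(2R)-6-methylhept-5-en-2-yl]cycloocta-1,7-diene-1-carboxylate F2. CsF and PhNTf2 (DME, 23 °C) exchange the enol silyl group for triflate to give the 4-O-tert-butyldimethylsilyl ether of 15 F3. HF·pyridine (THF) frees the alcohol and the route is rejoined at 15.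

Step 10. Elimination from the hindered oxyphosphonium ion may outrun substitution. The fallback inverts C3 by oxidation and reduction and sets out from 15. DMP (NaHCO3, CH2Cl2) gives methyl (3S,6R)-6-methyl-3-[(2R)-6-methylhept-5-en-2-yl]-4-oxo-2-(trifluoromethanesulfonyloxy)cycloocta-1,7-diene-1-carboxylate F4. Excess iBu2AlH (CH2Cl2, −78 °C) should then deliver hydride to the ketone from the face opposite the neighbouring side chain and reduce the ester as well, so the route is rejoined at 17.

Further compounds
F1 | step 8 | methyl (5R)-4-[(3R)-1-hydroxy-5,5-dimethoxy-3-methylpentyl]-5,9-dimethyl-3-oxodec-8-enoate | COC(=O)CC(=O)C([C@H](C)CCC=C(C)C)C(O)C[C@@H](C)CC(OC)OC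
F2 | step 9 | methyl (3R,4S,6R)-2,4-bis(tert-butyldimethylsilyloxy)-6-methyl-3-[(2R)-6-methylhept-5-en-2-yl]cycloocta-1,7-diene-1-carboxylate | CC(C)(C)[Si](C)(C)O[C@H]1C[C@@H](C)/C=C\C(C(=O)OC)=C(O[Si](C)(C)C(C)(C)C)/[C@@H]1[C@H](C)CCC=C(C)C
F3 | step 9 | methyl (3R,4S,6R)-4-(tert-butyldimethylsilyloxy)-6-methyl-3-[(2R)-6-methylhept-5-en-2-yl]-2-(trifluoromethanesulfonyloxy)cycloocta-1,7-diene-1-carboxylate | CC(C)(C)[Si](C)(C)O[C@H]1C[C@@H](C)/C=C\C(C(=O)OC)=C(OS(=O)(=O)C(F)(F)F)/[C@@H]1[C@H](C)CCC=C(C)C
F4 | step 10 | methyl (3S,6R)-6-methyl-3-[(2R)-6-methylhept-5-en-2-yl]-4-oxo-2-(trifluoromethanesulfonyloxy)cycloocta-1,7-diene-1-carboxylate | O=C1C[C@@H](C)/C=C\C(C(=O)OC)=C(OS(=O)(=O)C(F)(F)F)/[C@@H]1[C@H](C)CCC=C(C)C
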